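## Structural features

The target is a trans-1-aryl-1,2-dihydronaphthalene lignan. Ring A is a 6-methoxy-7-hydroxy arene fused to the partly saturated ring B, and C1 of ring B carries the pendant 4-hydroxy-3-methoxyphenyl ring C. The only stereocentres are C1 (S, doubly benzylic) and C2 (R, bearing the acetoxymethyl carbon C9); they are adjacent and trans, so they have to be set as a pair. C3 carries the formyl carbon C10 and is joined to C4 by a double bond conjugated with both the aldehyde and ring A. The fragile groups are the enal (nucleophiles, hydride), the primary acetate (hydride, strong base), the two oxidisable phenols, and the dihydronaphthalene core, which can aromatise or epimerise at C1 under forcing conditions. Rings A and C carry the same guaiacyl oxygenation, so electrophilic substitution cannot tell them apart, and ring A needs a pre-installed handle ortho to C1 for the carbon that becomes C4. The real difficulty is to close ring B with the C3=C4 alkene and the C10 carbonyl correctly placed without disturbing the preset C1/C2 pair. The key step uses the C4(H)=C3–C10(=O) unit next to ring A, which is what a carbonyl–alkyne exchange between a ring A aldehyde (C4) and a nitrogen-polarised C3≡C10 alkyne leaves behind.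

## Logic of the disconnections

**29 ⇒ 28 ⇒ 27 ⇒ 26.** The two phenolic O–H bonds are traced back to O–Si bonds and the C9 O–acyl bond is cut. The acetate cannot pass through hydride or organolithium steps, and free phenols would be acetylated together with C9–OH. The gain is that 26 carries only inert ethers. The demand is orthogonality: the alkyl silyl ether at C9 must leave under acid while the aryl silyl ethers stay, and the aryl silyl ethers must later leave under buffered fluoride while the acetate stays.

**26 ⇒ 25 ⇒ 24.** The C10–H bond of the aldehyde is exchanged for the C10–N bond of an imide. This is the oxidation level the ring closure delivers. The demand is 1,2-selective hydride delivery to 24 and an oxidant that touches only the allylic alcohol of 25.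

**24 ⇒ 22.** The C3=C4 double bond is cut and the C10 oxygen is returned to C4. Ring B opens to an arene aldehyde and a C3≡C10 alkyne bearing nitrogen on C10. This is the most simplifying cut: it removes the ring and the trisubstituted alkene, touches no stereocentre, and leaves C1 and C2 on an acyclic chain where auxiliary chemistry can set them. The demand is a Lewis acid that activates the aldehyde without stripping silyl ethers, and an alkyne whose polarisation places carbon on C4 and oxygen on C10.

**22 ⇒ 20 + 21 and 20 ⇒ 19.** The C10–N bond and then the C10–Br bond are cut. The nitrogen is introduced last because the N-alkynyl group is acid- and nucleophile-sensitive. The demand is a copper-catalysed N-alkynylation mild enough for an aryl aldehyde and a propargylic stereocentre.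

**19 ⇒ 17.** The C4–C4a bond is cut; C4 comes from a formamide and ring A is metalated at its bromide. This is placed before the nitrogen is attached, not after. An aryllithium ortho to C1 would add across a C3≡C10 N-alkynyl group (5-exo-dig), and at the earlier imide stage it would acylate itself (Parham-type). At the terminal alkyne stage the alkyne protects itself as its acetylide. The demand is that the aryllithium is formylated selectively.

**17 ⇒ 16 ⇒ 15 ⇒ 14.** The C3≡C10 triple bond is cut to a C3 aldehyde plus a one-carbon diazophosphonate, and the aldehyde is traced to the acyl oxazolidinone. The acyl carbon of the auxiliary thus becomes C3. The demand is that C2, alpha to the aldehyde in 16, does not epimerise.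

**14 ⇒ 13 ⇒ 11.** The C2–C9 bond is cut to an enolate and a formaldehyde equivalent. The auxiliary already present controls the face. Silylation before reductive removal of the auxiliary is essential, because only then are the two CH2O arms on C2 different.

**11 ⇒ 7 + 10 (10 ⇐ 9 ⇐ 8).** The C1–aryl bond to ring C is cut. Ring A must sit on the enoyl partner and ring C must be the nucleophile: only this assignment lets one auxiliary set both C1 (S) and C2 (R) in the trans sense. The demand is high facial selectivity on an ortho-substituted cinnamoyl imide.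

**7 ⇒ 2 + 6; 6 ⇒ 3 + 4; 2 ⇒ 1.** The C1=C2 alkene and the N-acyl bond are cut, leading to the protected ring A aldehyde, a phosphonoacetic acid and the (R)-auxiliary. The ring A aldehyde carbon becomes C1 and its bromine marks the future C4a, which matches the oxygenation pattern of the target.

## Other disconnections considered

**Alternative 1:** The cut is across C2–C3 and C1–C8a at once. It opens ring B and a fused ether ring to the achiral 1,6-enyne A1, an aryl propargyl (E)-cinnamyl ether built from two vanillin-type halves. In the forward step the cationic complex from (R)-DTBM-MeO-BIPHEP(AuCl)2 and AgSbF6 would activate the alkyne; the alkene would attack to give a cyclopropyl gold carbene, and ring A would close on C1 para to its methoxy group, giving the trans tetrahydronaphthofuran A2. In its favour: both ring B bonds and both stereocentres form in one catalytic step, the trans relation follows stereospecifically from the (E)-alkene, no auxiliary is needed, and A1 is only a few steps from cheap phenols. On stereochemical economy and on step count to the carbocycle it is the better plan. Against it here: A2 ties C9 and C10 together as a cyclic ether. Reaching the target needs site-selective oxidation of the allylic C10 methylene next to a tertiary allylic C2–H and electron-rich arenes, then ring opening and differentiation of two primary alcohols. The chosen plan has C9 and C10 differentiated from the start. The enantioselectivity of a digold catalyst is also hard to predict for a new, heavily oxygenated substrate, whereas the auxiliary steps are predictable.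

**Alternative 2:** The cut removes C4a–C8a, C5–C6 and C7–C8, so that rings A and B arise together from the 1,7-diyne A3 and 1,2-bis(pinacolboryl)ethyne A4. CpCo(CO)2 would couple the two tethered alkynes to a cobaltacyclopentadiene, insert A4 and release the diboryl tetralin A5. In its favour: ring A is made and not functionalised, so no halogen–metal exchange or regiochemical problem on a guaiacyl ring arises, and two rings close in one step. On convergence of ring construction it is the better plan, and in reliability of an intramolecular ring B closure it is the equal of the chosen plan. Against it here: A3 needs four contiguous stereocentres on an open chain, two of which (C3, C4) are destroyed later by elimination to C3=C4 and oxidation of C10. The two C–B bonds at C6 and C7 must end as one methoxy and one hydroxy group with nothing to tell them apart. The acetate has to survive the whole endgame. Overall it would be longer and less selective than the chosen plan.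

**Alternative 3:** The cut is the C2–C3 bond, read as the product of a [3,3] shift. It leads to the ten-membered benzo-fused allylic lactone A6. After enolisation and O-silylation, A6 would rearrange across the ring and contract to the tetralin acid A7, with a vinyl group on C2 and the carboxyl on C3. In its favour: the ring-forming step itself sets C2 relative to C1 through an ordered transannular transition state, and the C3 carboxyl carbon arrives at the right place. In creating stereochemistry during ring formation it is better than the chosen key step, which creates none. Against it here: a ten-membered lactone with defined alkene geometry is costly to make, and a chair or boat transition state in a medium ring is hard to predict. The C4 silyloxy centre is built only to be eliminated. The vinyl group has one carbon too many and must be cleaved oxidatively in the presence of electron-rich arenes. The step count would clearly exceed that of the chosen plan.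

Key step: step 14

Assumption: the target is the trans-(1S,2R) isomer encoded in the SMILES; labels C1–C10 follow the lignan numbering used above, and CIP descriptors at C2 change along the route only because substituent priorities change.

## Route

Step 1
Reactants: 1 6-bromoisovanillin (2-bromo-5-hydroxy-4-methoxybenzaldehyde)
Product: 2 2-bromo-4-methoxy-5-(triisopropylsilyloxy)benzaldehyde
Conditions: TIPSCl, imidazole, DMF, rt
Reagents that add atoms: triisopropylsilyl chloride, CC(C)[Si](Cl)(C(C)C)C(C)C
Why: Imidazole-promoted O-silylation of the phenol; the bulky, non-chelating aryl silyl ether is chosen over acetal-type ethers because it should survive TiCl4 (step 6), organolithiums (step 11) and BF3·OEt2 (step 14) and leaves at the end under buffered fluoride.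

Step 2
Reactants: 3 diethylphosphonoacetic acid; 4 (R)-4-benzyl-2-oxazolidinone
Product: 6 diethyl {2-[(R)-4-benzyl-2-oxooxazolidin-3-yl]-2-oxoethyl}phosphonate, via 2-(diethoxyphosphoryl)acetic pivalic anhydride 5 (not isolated)
Conditions: PivCl, Et3N, THF, −20 °C; then 4, LiCl, −20 °C → rt
Reagents that add atoms: none
Why: N-acylation of the oxazolidinone through a mixed pivalic anhydride activated by LiCl/Et3N; the hindered pivaloyl carbonyl directs attack to the phosphonoacetyl carbonyl, and no stereocentre is touched.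

Step 3
Reactants: 2 2-bromo-4-methoxy-5-(triisopropylsilyloxy)benzaldehyde; 6 diethyl {2-[(R)-4-benzyl-2-oxooxazolidin-3-yl]-2-oxoethyl}phosphonate
Product: 7 (R)-4-benzyl-3-{(E)-3-[2-bromo-4-methoxy-5-(triisopropylsilyloxy)phenyl]acryloyl}oxazolidin-2-one
Conditions: LiCl, i-Pr2NEt, MeCN, rt
Reagents that add atoms: none
Why: Horner–Wadsworth–Emmons olefination under mild LiCl/amine conditions; the stabilised lithium-chelated phosphonate anion should give the (E)-enoyl imide, and the aryl bromide and silyl ether are spectators.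

Step 4
Reactants: 8 4-bromo-2-methoxyphenol
Product: 9 (4-bromo-2-methoxyphenoxy)triisopropylsilane
Conditions: TIPSCl, imidazole, DMF, rt
Reagents that add atoms: triisopropylsilyl chloride, CC(C)[Si](Cl)(C(C)C)C(C)C
Why: O-silylation of the phenol so that the bromide can be turned into a Grignard reagent.

Step 5
Reactants: 9 (4-bromo-2-methoxyphenoxy)triisopropylsilane; 7 (R)-4-benzyl-3-{(E)-3-[2-bromo-4-methoxy-5-(triisopropylsilyloxy)phenyl]acryloyl}oxazolidin-2-one
Product: 11 (R)-4-benzyl-3-{(3S)-3-[2-bromo-4-methoxy-5-(triisopropylsilyloxy)phenyl]-3-[3-methoxy-4-(triisopropylsilyloxy)phenyl]propanoyl}oxazolidin-2-one, via [3-methoxy-4-(triisopropylsilyloxy)phenyl]magnesium bromide 10 (not isolated)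
Conditions: 9, Mg, THF, reflux; then CuBr·SMe2 (1.2 equiv), THF/Me2S, −40 °C; 7, −40 → −10 °C; aq. NH4Cl
Reagents that add atoms: none
Why: Copper-mediated conjugate addition of an aryl Grignard reagent to an N-enoyl oxazolidinone; in the magnesium-chelated syn-s-cis conformer the C4 benzyl group covers one face of C1, so ring C should add to the opposite face and give the (S)-diarylmethine; the ring A bromide does not exchange with an arylmagnesium at this temperature.

Step 6
Reactants: 11 (R)-4-benzyl-3-{(3S)-3-[2-bromo-4-methoxy-5-(triisopropylsilyloxy)phenyl]-3-[3-methoxy-4-(triisopropylsilyloxy)phenyl]propanoyl}oxazolidin-2-one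
Product: 13 (R)-4-benzyl-3-{(2S,3S)-3-[2-bromo-4-methoxy-5-(triisopropylsilyloxy)phenyl]-2-(hydroxymethyl)-3-[3-methoxy-4-(triisopropylsilyloxy)phenyl]propanoyl}oxazolidin-2-one, via trichlorotitanium (Z)-enolate of the imide 12 (not isolated)
Conditions: TiCl4 (1.05 equiv), i-Pr2NEt (1.1 equiv), CH2Cl2, 0 °C; then 1,3,5-trioxane (1.1 equiv), TiCl4 (1.05 equiv), 0 °C; aq. NH4Cl
Reagents that add atoms: 1,3,5-trioxane, C1OCOCO1
Why: Soft enolisation gives the chelated (Z)-titanium enolate, and TiCl4-activated trioxane (a formaldehyde equivalent) should attack the enolate face anti to the C4 benzyl group in an aldol-type hydroxymethylation; this sets C2 in the sense that becomes trans to the C1 aryl group in ring B, and the enolate is far more nucleophilic than the silylated arenes.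

Step 7
Reactants: 13 (R)-4-benzyl-3-{(2S,3S)-3-[2-bromo-4-methoxy-5-(triisopropylsilyloxy)phenyl]-2-(hydroxymethyl)-3-[3-methoxy-4-(triisopropylsilyloxy)phenyl]propanoyl}oxazolidin-2-one
Product: 14 (R)-4-benzyl-3-{(2S,3S)-3-[2-bromo-4-methoxy-5-(triisopropylsilyloxy)phenyl]-2-[(tert-butyldimethylsilyloxy)methyl]-3-[3-methoxy-4-(triisopropylsilyloxy)phenyl]propanoyl}oxazolidin-2-one
Conditions: TBSCl, imidazole, DMF, rt
Reagents that add atoms: tert-butyldimethylsilyl chloride, CC(C)(C)[Si](C)(C)Cl
Why: Silylation of the primary alcohol marks this arm as C9 before the acyl carbon is reduced, so the two CH2O arms on C2 stay different and the C2 configuration is kept.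

Step 8
Reactants: 14 (R)-4-benzyl-3-{(2S,3S)-3-[2-bromo-4-methoxy-5-(triisopropylsilyloxy)phenyl]-2-[(tert-butyldimethylsilyloxy)methyl]-3-[3-methoxy-4-(triisopropylsilyloxy)phenyl]propanoyl}oxazolidin-2-one
Product: 15 (2R,3S)-3-[2-bromo-4-methoxy-5-(triisopropylsilyloxy)phenyl]-2-[(tert-butyldimethylsilyloxy)methyl]-3-[3-methoxy-4-(triisopropylsilyloxy)phenyl]propan-1-ol
Conditions: LiBH4, MeOH (1 equiv), THF, 0 °C
Reagents that add atoms: none
Why: Reductive cleavage of the N-acyl oxazolidinone by hydride attack at the exocyclic carbonyl releases the auxiliary and the primary alcohol (the future C3) without enolisation, so C2 is not epimerised; silyl ethers and the aryl bromide are inert.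

Step 9
Reactants: 15 (2R,3S)-3-[2-bromo-4-methoxy-5-(triisopropylsilyloxy)phenyl]-2-[(tert-butyldimethylsilyloxy)methyl]-3-[3-methoxy-4-(triisopropylsilyloxy)phenyl]propan-1-ol
Product: 16 (2S,3S)-3-[2-bromo-4-methoxy-5-(triisopropylsilyloxy)phenyl]-2-[(tert-butyldimethylsilyloxy)methyl]-3-[3-methoxy-4-(triisopropylsilyloxy)phenyl]propanal
Conditions: Dess–Martin periodinane, CH2Cl2, 0 °C → rt
Reagents that add atoms: none
Why: Dess–Martin oxidation is non-basic and should give the alpha-branched aldehyde without epimerisation at C2; the aldehyde is used directly.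

Step 10
Reactants: 16 (2S,3S)-3-[2-bromo-4-methoxy-5-(triisopropylsilyloxy)phenyl]-2-[(tert-butyldimethylsilyloxy)methyl]-3-[3-methoxy-4-(triisopropylsilyloxy)phenyl]propanal
Product: 17 (3R,4S)-4-[2-bromo-4-methoxy-5-(triisopropylsilyloxy)phenyl]-3-[(tert-butyldimethylsilyloxy)methyl]-4-[3-methoxy-4-(triisopropylsilyloxy)phenyl]but-1-yne
Conditions: dimethyl (1-diazo-2-oxopropyl)phosphonate, K2CO3, MeOH/THF, 0 °C → rt
Reagents that add atoms: dimethyl (1-diazo-2-oxopropyl)phosphonate, COP(=O)(OC)C(=[N+]=[N-])C(C)=O
Why: Ohira–Bestmann (Seyferth–Gilbert) homologation: the diazomethylphosphonate anion formed in situ adds to the aldehyde, phosphate and N2 are lost and a 1,2-hydrogen shift gives the terminal alkyne with C10 as the new carbon; no alkyllithium is used, so the aryl bromide survives, and the low temperature limits enolisation at C2.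

Step 11
Reactants: 17 (3R,4S)-4-[2-bromo-4-methoxy-5-(triisopropylsilyloxy)phenyl]-3-[(tert-butyldimethylsilyloxy)methyl]-4-[3-methoxy-4-(triisopropylsilyloxy)phenyl]but-1-yne
Product: 19 2-{(1S,2R)-2-[(tert-butyldimethylsilyloxy)methyl]-1-[3-methoxy-4-(triisopropylsilyloxy)phenyl]but-3-yn-1-yl}-5-methoxy-4-(triisopropylsilyloxy)benzaldehyde, via C,C-dilithio intermediate 18 (not isolated)
Conditions: MeLi (1.05 equiv), THF, −78 °C; t-BuLi (2.1 equiv), −78 °C; DMF (3 equiv), −78 °C; AcOH, then aq. NH4Cl
Reagents that add atoms: N,N-dimethylformamide, CN(C)C=O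
Why: MeLi deprotonates the alkyne without exchanging the aryl bromide, t-BuLi then performs bromine–lithium exchange, and the aryllithium is formylated by DMF at −78 °C while the lithium acetylide neither adds to DMF at that temperature nor accepts carbolithiation; doing this before the nitrogen is on the alkyne removes the 5-exo-dig trap.

Step 12
Reactants: 19 2-{(1S,2R)-2-[(tert-butyldimethylsilyloxy)methyl]-1-[3-methoxy-4-(triisopropylsilyloxy)phenyl]but-3-yn-1-yl}-5-methoxy-4-(triisopropylsilyloxy)benzaldehyde
Product: 20 2-{(1S,2R)-4-bromo-2-[(tert-butyldimethylsilyloxy)methyl]-1-[3-methoxy-4-(triisopropylsilyloxy)phenyl]but-3-yn-1-yl}-5-methoxy-4-(triisopropylsilyloxy)benzaldehyde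
Conditions: NBS (1.1 equiv), AgNO3 (0.1 equiv), acetone, rt, dark
Reagents that add atoms: N-bromosuccinimide, O=C1CCC(=O)N1Br
Why: Silver-catalysed bromination of a terminal alkyne through its silver acetylide is fast and neutral, so the aldehyde, the silyl ethers and the arenes should be untouched.

Step 13
Reactants: 20 2-{(1S,2R)-4-bromo-2-[(tert-butyldimethylsilyloxy)methyl]-1-[3-methoxy-4-(triisopropylsilyloxy)phenyl]but-3-yn-1-yl}-5-methoxy-4-(triisopropylsilyloxy)benzaldehyde; 21 2-oxazolidinone
Product: 22 2-{(1S,2R)-2-[(tert-butyldimethylsilyloxy)methyl]-1-[3-methoxy-4-(triisopropylsilyloxy)phenyl]-4-(2-oxooxazolidin-3-yl)but-3-yn-1-yl}-5-methoxy-4-(triisopropylsilyloxy)benzaldehyde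
Conditions: CuSO4·5H2O (0.15 equiv), 1,10-phenanthroline (0.3 equiv), K3PO4 (2 equiv), toluene, 70 °C
Reagents that add atoms: none
Why: Copper-catalysed N-alkynylation of a carbamate with a 1-bromoalkyne; the heterogeneous phosphate base is too weak to enolise anything in the substrate, the aryl aldehyde has no alpha-hydrogen, and no aryl halide remains to compete.

Step 14
Reactants: 22 2-{(1S,2R)-2-[(tert-butyldimethylsilyloxy)methyl]-1-[3-methoxy-4-(triisopropylsilyloxy)phenyl]-4-(2-oxooxazolidin-3-yl)but-3-yn-1-yl}-5-methoxy-4-(triisopropylsilyloxy)benzaldehyde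
Product: 24 3-{(1S,2R)-2-[(tert-butyldimethylsilyloxy)methyl]-6-methoxy-1-[3-methoxy-4-(triisopropylsilyloxy)phenyl]-7-(triisopropylsilyloxy)-1,2-dihydronaphthalene-3-carbonyl}oxazolidin-2-one, via fused 2-amino-2H-oxete 23 (not isolated)
Conditions: BF3·OEt2 (0.5 equiv), 4 Å MS, CH2Cl2, −40 → 0 °C; Et3N, aq. NaHCO3
Reagents that add atoms: none
Why: BF3·OEt2 binds the ring A aldehyde oxygen and the nitrogen-polarised alkyne attacks C4 through its beta carbon C3, closing ring B in a 6-exo mode (exo-dig for the alkyne, exo-trig for the carbonyl) and leaving C10 as an exocyclic keteniminium carbon. The alkoxide on C4 then closes onto C10 to give the fused 2-amino-2H-oxete 23, and conrotatory 4π ring opening breaks C4–O and delivers the endocyclic C3=C4 alkene with C10 as the imide carbonyl. The closest known reaction type is the Lewis acid-promoted ring-closing ynamide–carbonyl metathesis (hetero-(2+2) addition followed by retro-electrocyclisation) of aldehyde-tethered N-alkynyl oxazolidinones. No stereocentre is created: C4 is stereogenic only in 23 and ends sp2, and C1 and C2 have no acidic hydrogen under Lewis acid conditions, so the preset pair should be retained. The selectivity needed is regiochemical (C3–C4 and not C10–C4 bonding), and it is secured twice: the nitrogen lone pair makes C3 the nucleophilic and C10 the electrophilic alkyne carbon, and the tether offers a six-membered ring for C3 against a seven-membered ring for C10. Chemoselectivity toward the silyl ethers and the electron-rich arenes rests on a fast intramolecular reaction at low temperature with a substoichiometric, mild Lewis acid. The alkene geometry is fixed by the ring.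

Step 15
Reactants: 24 3-{(1S,2R)-2-[(tert-butyldimethylsilyloxy)methyl]-6-methoxy-1-[3-methoxy-4-(triisopropylsilyloxy)phenyl]-7-(triisopropylsilyloxy)-1,2-dihydronaphthalene-3-carbonyl}oxazolidin-2-one
Product: 25 {(1S,2R)-2-[(tert-butyldimethylsilyloxy)methyl]-6-methoxy-1-[3-methoxy-4-(triisopropylsilyloxy)phenyl]-7-(triisopropylsilyloxy)-1,2-dihydronaphthalen-3-yl}methanol
Conditions: i-Bu2AlH (4 equiv), CH2Cl2, −78 °C; aq. potassium sodium tartrate (KNaC4H4O6)
Reagents that add atoms: none
Why: Low-temperature i-Bu2AlH reduction of the activated enoyl imide should proceed by 1,2-hydride delivery to the exocyclic carbonyl, giving the allylic alcohol and releasing 2-oxazolidinone; silyl ethers are inert.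

Step 16
Reactants: 25 {(1S,2R)-2-[(tert-butyldimethylsilyloxy)methyl]-6-methoxy-1-[3-methoxy-4-(triisopropylsilyloxy)phenyl]-7-(triisopropylsilyloxy)-1,2-dihydronaphthalen-3-yl}methanol
Product: 26 (1S,2R)-2-[(tert-butyldimethylsilyloxy)methyl]-6-methoxy-1-[3-methoxy-4-(triisopropylsilyloxy)phenyl]-7-(triisopropylsilyloxy)-1,2-dihydronaphthalene-3-carbaldehyde
Conditions: MnO2 (activated, excess), CH2Cl2, rt
Reagents that add atoms: none
Why: MnO2 oxidises allylic alcohols selectively to enals under neutral conditions, which should spare the doubly benzylic C1–H and avoid aromatisation.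

Step 17
Reactants: 26 (1S,2R)-2-[(tert-butyldimethylsilyloxy)methyl]-6-methoxy-1-[3-methoxy-4-(triisopropylsilyloxy)phenyl]-7-(triisopropylsilyloxy)-1,2-dihydronaphthalene-3-carbaldehyde
Product: 27 (1S,2R)-2-(hydroxymethyl)-6-methoxy-1-[3-methoxy-4-(triisopropylsilyloxy)phenyl]-7-(triisopropylsilyloxy)-1,2-dihydronaphthalene-3-carbaldehyde
Conditions: HCl (1 M aq.), THF, 0 °C → rt
Reagents that add atoms: none
Why: Acid hydrolysis removes a primary alkyl tert-butyldimethylsilyl ether much faster than hindered aryl triisopropylsilyl ethers; water and not an alcohol is the co-solvent so that the hydroxy enal is not trapped as a cyclic acetal.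

Step 18
Reactants: 27 (1S,2R)-2-(hydroxymethyl)-6-methoxy-1-[3-methoxy-4-(triisopropylsilyloxy)phenyl]-7-(triisopropylsilyloxy)-1,2-dihydronaphthalene-3-carbaldehyde
Product: 28 {(1S,2R)-3-formyl-6-methoxy-1-[3-methoxy-4-(triisopropylsilyloxy)phenyl]-7-(triisopropylsilyloxy)-1,2-dihydronaphthalen-2-yl}methyl acetate
Conditions: Ac2O, pyridine, DMAP (cat.), CH2Cl2, 0 °C
Reagents that add atoms: acetic anhydride, CC(=O)OC(C)=O
Why: Standard O-acetylation of the only free hydroxyl; both phenols are still silylated, so no selectivity problem arises.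

Step 19
Reactants: 28 {(1S,2R)-3-formyl-6-methoxy-1-[3-methoxy-4-(triisopropylsilyloxy)phenyl]-7-(triisopropylsilyloxy)-1,2-dihydronaphthalen-2-yl}methyl acetate
Product: 29 [(1S,2R)-3-formyl-7-hydroxy-1-(4-hydroxy-3-methoxyphenyl)-6-methoxy-1,2-dihydronaphthalen-2-yl]methyl acetate (CNP0549177.1)
Conditions: TBAF (2.4 equiv), AcOH (2.6 equiv), THF, 0 °C
Reagents that add atoms: none
Why: Fluoride cleaves aryl silyl ethers rapidly, and buffering with acetic acid keeps the medium near neutral so that the acetate, the enal and the C1/C2 centres should be unaffected.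

## Compound list

1 | 6-bromoisovanillin (2-bromo-5-hydroxy-4-methoxybenzaldehyde) | COc1cc(Br)c(C=O)cc1O | starting material
2 | 2-bromo-4-methoxy-5-(triisopropylsilyloxy)benzaldehyde | COc1cc(Br)c(C=O)cc1O[Si](C(C)C)(C(C)C)C(C)C | intermediate
3 | diethylphosphonoacetic acid | CCOP(=O)(CC(=O)O)OCC | starting material
4 | (R)-4-benzyl-2-oxazolidinone | O=C1N[C@H](Cc2ccccc2)CO1 | starting material
5 | 2-(diethoxyphosphoryl)acetic pivalic anhydride (not isolated) | CCOP(=O)(CC(=O)OC(=O)C(C)(C)C)OCC | intermediate
6 | diethyl {2-[(R)-4-benzyl-2-oxooxazolidin-3-yl]-2-oxoethyl}phosphonate | CCOP(=O)(CC(=O)N1[C@H](Cc2ccccc2)COC1=O)OCC | intermediate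
7 | (R)-4-benzyl-3-{(E)-3-[2-bromo-4-methoxy-5-(triisopropylsilyloxy)phenyl]acryloyl}oxazolidin-2-one | COc1cc(Br)c(/C=C/C(=O)N2[C@H](Cc3ccccc3)COC2=O)cc1O[Si](C(C)C)(C(C)C)C(C)C | intermediate
8 | 4-bromo-2-methoxyphenol | COc1cc(Br)ccc1O | starting material
9 | (4-bromo-2-methoxyphenoxy)triisopropylsilane | COc1cc(Br)ccc1O[Si](C(C)C)(C(C)C)C(C)C | intermediate
10 | [3-methoxy-4-(triisopropylsilyloxy)phenyl]magnesium bromide (not isolated) | COc1cc([Mg]Br)ccc1O[Si](C(C)C)(C(C)C)C(C)C | intermediate
11 | (R)-4-benzyl-3-{(3S)-3-[2-bromo-4-methoxy-5-(triisopropylsilyloxy)phenyl]-3-[3-methoxy-4-(triisopropylsilyloxy)phenyl]propanoyl}oxazolidin-2-one | COc1cc([C@@H](c2cc(O[Si](C(C)C)(C(C)C)C(C)C)c(OC)cc2Br)CC(=O)N2[C@H](Cc3ccccc3)COC2=O)ccc1O[Si](C(C)C)(C(C)C)C(C)C | intermediate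
12 | trichlorotitanium (Z)-enolate of 11 (not isolated) | COc1cc([C@@H](c2cc(O[Si](C(C)C)(C(C)C)C(C)C)c(OC)cc2Br)/C=C(\O[Ti](Cl)(Cl)Cl)N2[C@H](Cc3ccccc3)COC2=O)ccc1O[Si](C(C)C)(C(C)C)C(C)C | intermediate
13 | (R)-4-benzyl-3-{(2S,3S)-3-[2-bromo-4-methoxy-5-(triisopropylsilyloxy)phenyl]-2-(hydroxymethyl)-3-[3-methoxy-4-(triisopropylsilyloxy)phenyl]propanoyl}oxazolidin-2-one | COc1cc([C@@H](c2cc(O[Si](C(C)C)(C(C)C)C(C)C)c(OC)cc2Br)[C@@H](CO)C(=O)N2[C@H](Cc3ccccc3)COC2=O)ccc1O[Si](C(C)C)(C(C)C)C(C)C | intermediate
14 | (R)-4-benzyl-3-{(2S,3S)-3-[2-bromo-4-methoxy-5-(triisopropylsilyloxy)phenyl]-2-[(tert-butyldimethylsilyloxy)methyl]-3-[3-methoxy-4-(triisopropylsilyloxy)phenyl]propanoyl}oxazolidin-2-one | COc1cc([C@@H](c2cc(O[Si](C(C)C)(C(C)C)C(C)C)c(OC)cc2Br)[C@@H](CO[Si](C)(C)C(C)(C)C)C(=O)N2[C@H](Cc3ccccc3)COC2=O)ccc1O[Si](C(C)C)(C(C)C)C(C)C | intermediate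
15 | (2R,3S)-3-[2-bromo-4-methoxy-5-(triisopropylsilyloxy)phenyl]-2-[(tert-butyldimethylsilyloxy)methyl]-3-[3-methoxy-4-(triisopropylsilyloxy)phenyl]propan-1-ol | COc1cc([C@@H](c2cc(O[Si](C(C)C)(C(C)C)C(C)C)c(OC)cc2Br)[C@@H](CO[Si](C)(C)C(C)(C)C)CO)ccc1O[Si](C(C)C)(C(C)C)C(C)C | intermediate
16 | (2S,3S)-3-[2-bromo-4-methoxy-5-(triisopropylsilyloxy)phenyl]-2-[(tert-butyldimethylsilyloxy)methyl]-3-[3-methoxy-4-(triisopropylsilyloxy)phenyl]propanal | COc1cc([C@@H](c2cc(O[Si](C(C)C)(C(C)C)C(C)C)c(OC)cc2Br)[C@@H](CO[Si](C)(C)C(C)(C)C)C=O)ccc1O[Si](C(C)C)(C(C)C)C(C)C | intermediate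
17 | (3R,4S)-4-[2-bromo-4-methoxy-5-(triisopropylsilyloxy)phenyl]-3-[(tert-butyldimethylsilyloxy)methyl]-4-[3-methoxy-4-(triisopropylsilyloxy)phenyl]but-1-yne | COc1cc([C@@H](c2cc(O[Si](C(C)C)(C(C)C)C(C)C)c(OC)cc2Br)[C@@H](CO[Si](C)(C)C(C)(C)C)C#C)ccc1O[Si](C(C)C)(C(C)C)C(C)C | intermediate
18 | C,C-dilithio intermediate (ring A aryllithium and lithium acetylide; not isolated) | COc1cc([C@@H](c2cc(O[Si](C(C)C)(C(C)C)C(C)C)c(OC)cc2[Li])[C@@H](CO[Si](C)(C)C(C)(C)C)C#C[Li])ccc1O[Si](C(C)C)(C(C)C)C(C)C | intermediate
19 | 2-{(1S,2R)-2-[(tert-butyldimethylsilyloxy)methyl]-1-[3-methoxy-4-(triisopropylsilyloxy)phenyl]but-3-yn-1-yl}-5-methoxy-4-(triisopropylsilyloxy)benzaldehyde | COc1cc([C@@H](c2cc(O[Si](C(C)C)(C(C)C)C(C)C)c(OC)cc2C=O)[C@@H](CO[Si](C)(C)C(C)(C)C)C#C)ccc1O[Si](C(C)C)(C(C)C)C(C)C | intermediate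
20 | 2-{(1S,2R)-4-bromo-2-[(tert-butyldimethylsilyloxy)methyl]-1-[3-methoxy-4-(triisopropylsilyloxy)phenyl]but-3-yn-1-yl}-5-methoxy-4-(triisopropylsilyloxy)benzaldehyde | COc1cc([C@@H](c2cc(O[Si](C(C)C)(C(C)C)C(C)C)c(OC)cc2C=O)[C@@H](CO[Si](C)(C)C(C)(C)C)C#CBr)ccc1O[Si](C(C)C)(C(C)C)C(C)C | intermediate
21 | 2-oxazolidinone | O=C1NCCO1 | starting material
22 | 2-{(1S,2R)-2-[(tert-butyldimethylsilyloxy)methyl]-1-[3-methoxy-4-(triisopropylsilyloxy)phenyl]-4-(2-oxooxazolidin-3-yl)but-3-yn-1-yl}-5-methoxy-4-(triisopropylsilyloxy)benzaldehyde (key-step precursor) | COc1cc([C@@H](c2cc(O[Si](C(C)C)(C(C)C)C(C)C)c(OC)cc2C=O)[C@@H](CO[Si](C)(C)C(C)(C)C)C#CN2CCOC2=O)ccc1O[Si](C(C)C)(C(C)C)C(C)C | intermediate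
23 | 2-amino-2H-oxete fused to ring B at C3–C4 (C4 configuration transient; not isolated) | COc1cc([C@H]2c3cc(O[Si](C(C)C)(C(C)C)C(C)C)c(OC)cc3C5OC(N4CCOC4=O)=C5[C@@H]2CO[Si](C)(C)C(C)(C)C)ccc1O[Si](C(C)C)(C(C)C)C(C)C | intermediate
24 | 3-{(1S,2R)-2-[(tert-butyldimethylsilyloxy)methyl]-6-methoxy-1-[3-methoxy-4-(triisopropylsilyloxy)phenyl]-7-(triisopropylsilyloxy)-1,2-dihydronaphthalene-3-carbonyl}oxazolidin-2-one (key-step product) | COc1cc([C@H]2c3cc(O[Si](C(C)C)(C(C)C)C(C)C)c(OC)cc3C=C(C(=O)N3CCOC3=O)[C@@H]2CO[Si](C)(C)C(C)(C)C)ccc1O[Si](C(C)C)(C(C)C)C(C)C | intermediate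
25 | {(1S,2R)-2-[(tert-butyldimethylsilyloxy)methyl]-6-methoxy-1-[3-methoxy-4-(triisopropylsilyloxy)phenyl]-7-(triisopropylsilyloxy)-1,2-dihydronaphthalen-3-yl}methanol | COc1cc([C@H]2c3cc(O[Si](C(C)C)(C(C)C)C(C)C)c(OC)cc3C=C(CO)[C@@H]2CO[Si](C)(C)C(C)(C)C)ccc1O[Si](C(C)C)(C(C)C)C(C)C | intermediate
26 | (1S,2R)-2-[(tert-butyldimethylsilyloxy)methyl]-6-methoxy-1-[3-methoxy-4-(triisopropylsilyloxy)phenyl]-7-(triisopropylsilyloxy)-1,2-dihydronaphthalene-3-carbaldehyde | COc1cc([C@H]2c3cc(O[Si](C(C)C)(C(C)C)C(C)C)c(OC)cc3C=C(C=O)[C@@H]2CO[Si](C)(C)C(C)(C)C)ccc1O[Si](C(C)C)(C(C)C)C(C)C | intermediate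
27 | (1S,2R)-2-(hydroxymethyl)-6-methoxy-1-[3-methoxy-4-(triisopropylsilyloxy)phenyl]-7-(triisopropylsilyloxy)-1,2-dihydronaphthalene-3-carbaldehyde | COc1cc([C@H]2c3cc(O[Si](C(C)C)(C(C)C)C(C)C)c(OC)cc3C=C(C=O)[C@@H]2CO)ccc1O[Si](C(C)C)(C(C)C)C(C)C | intermediate
28 | {(1S,2R)-3-formyl-6-methoxy-1-[3-methoxy-4-(triisopropylsilyloxy)phenyl]-7-(triisopropylsilyloxy)-1,2-dihydronaphthalen-2-yl}methyl acetate | COc1cc([C@H]2c3cc(O[Si](C(C)C)(C(C)C)C(C)C)c(OC)cc3C=C(C=O)[C@@H]2COC(C)=O)ccc1O[Si](C(C)C)(C(C)C)C(C)C | intermediate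
29 | [(1S,2R)-3-formyl-7-hydroxy-1-(4-hydroxy-3-methoxyphenyl)-6-methoxy-1,2-dihydronaphthalen-2-yl]methyl acetate (CNP0549177.1) | COc1cc([C@H]2c3cc(O)c(OC)cc3C=C(C=O)[C@@H]2COC(C)=O)ccc1O | target

## Step count and least certain steps

Total step count: 19. Longest linear sequence: 17 steps (steps 1, 3 and 5–19, from 1 to 29); steps 2 and 4 are side branches.

**Step 14 (key step).** The most likely failure is hydration of the N-alkynyl group by adventitious water or acid, or loss of the C9 silyl ether, before the oxete has formed and opened. The keteniminium ion is a strong electrophile, and the Lewis acid stays bound to the imide product. The fallback makes the same C3–C4 bond by an ionic two-stage route and sets out from 22. Deliberate hydration (p-TsOH·H2O cat., wet CH2Cl2, 0 °C) would give the N-acyl oxazolidinone aldehyde F1. Soft enolisation and intramolecular aldol addition (TiCl4, i-Pr2NEt, CH2Cl2, −78 → −20 °C) would close ring B to the beta-hydroxy imide F2. Mesylation and elimination (MsCl, Et3N; then DBU) would bring the route back at 24.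

**Step 11.** The most likely failure is proton transfer from incompletely deprotonated alkyne to the aryllithium, which loses the bromine handle as C–H, or partial formylation at the acetylide carbon. Both follow from having two carbanions in one molecule. The fallback avoids organolithiums and sets out from 17. Stille coupling with tributyl(vinyl)stannane (Pd(PPh3)4, toluene, 100 °C) would give the styrene F3. Lemieux–Johnson cleavage (OsO4 cat., NaIO4, 2,6-lutidine, dioxane/H2O) would return to the route at 19.

**Step 10.** The most likely failure is epimerisation at C2 by enolisation of the hindered aldehyde in K2CO3/MeOH before it is trapped, or slow methanolysis of the aryl silyl ethers. The fallback is a Corey–Fuchs sequence from 16. CBr4, PPh3 and Et3N in CH2Cl2 at 0 °C would give the dibromoalkene F4. LDA (2.5 equiv, THF, −78 °C), an amide base that does not exchange the aryl bromide, would convert it into 17.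

**Step 8.** The most likely failure is hydride attack at the ring carbonyl of the hindered imide, which opens the auxiliary instead of releasing it. The fallback sets out from 14. Cleavage with LiSEt (EtSH, n-BuLi, THF, 0 °C) would give the thioester F5. Partial reduction with i-Bu2AlH (1.2 equiv, CH2Cl2, −78 °C) would then give aldehyde 16 directly, bypassing 15.

**Step 15.** The most likely failure is conjugate hydride delivery to the enoyl imide or attack at the oxazolidinone carbonyl, since the C3=C4 bond is activated by both the imide and ring A. The fallback sets out from 24. Transesterification with MeOMgBr (MeOH/CH2Cl2, 0 °C) would give the methyl ester F6. Ordinary enoate reduction with i-Bu2AlH (2.5 equiv, CH2Cl2, −78 °C) would return to the route at 25.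

## Further compounds

F1 | step 14 | 3-{(3S,4S)-4-[2-formyl-4-methoxy-5-(triisopropylsilyloxy)phenyl]-3-[(tert-butyldimethylsilyloxy)methyl]-4-[3-methoxy-4-(triisopropylsilyloxy)phenyl]butanoyl}oxazolidin-2-one | COc1cc([C@@H](c2cc(O[Si](C(C)C)(C(C)C)C(C)C)c(OC)cc2C=O)[C@@H](CO[Si](C)(C)C(C)(C)C)CC(=O)N2CCOC2=O)ccc1O[Si](C(C)C)(C(C)C)C(C)C
F2 | step 14 | 3-{(1S,2R)-2-[(tert-butyldimethylsilyloxy)methyl]-4-hydroxy-6-methoxy-1-[3-methoxy-4-(triisopropylsilyloxy)phenyl]-7-(triisopropylsilyloxy)-1,2,3,4-tetrahydronaphthalene-3-carbonyl}oxazolidin-2-one (C3 and C4 unassigned) | COc1cc([C@H]2c3cc(O[Si](C(C)C)(C(C)C)C(C)C)c(OC)cc3C(O)C(C(=O)N3CCOC3=O)[C@@H]2CO[Si](C)(C)C(C)(C)C)ccc1O[Si](C(C)C)(C(C)C)C(C)C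
F3 | step 11 | (3R,4S)-3-[(tert-butyldimethylsilyloxy)methyl]-4-[4-methoxy-5-(triisopropylsilyloxy)-2-vinylphenyl]-4-[3-methoxy-4-(triisopropylsilyloxy)phenyl]but-1-yne | COc1cc([C@@H](c2cc(O[Si](C(C)C)(C(C)C)C(C)C)c(OC)cc2C=C)[C@@H](CO[Si](C)(C)C(C)(C)C)C#C)ccc1O[Si](C(C)C)(C(C)C)C(C)C
F4 | step 10 | (3R,4S)-1,1-dibromo-4-[2-bromo-4-methoxy-5-(triisopropylsilyloxy)phenyl]-3-[(tert-butyldimethylsilyloxy)methyl]-4-[3-methoxy-4-(triisopropylsilyloxy)phenyl]but-1-ene | COc1cc([C@@H](c2cc(O[Si](C(C)C)(C(C)C)C(C)C)c(OC)cc2Br)[C@@H](CO[Si](C)(C)C(C)(C)C)C=C(Br)Br)ccc1O[Si](C(C)C)(C(C)C)C(C)C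
F5 | step 8 | S-ethyl (2S,3S)-3-[2-bromo-4-methoxy-5-(triisopropylsilyloxy)phenyl]-2-[(tert-butyldimethylsilyloxy)methyl]-3-[3-methoxy-4-(triisopropylsilyloxy)phenyl]propanethioate | COc1cc([C@@H](c2cc(O[Si](C(C)C)(C(C)C)C(C)C)c(OC)cc2Br)[C@@H](CO[Si](C)(C)C(C)(C)C)C(=O)SCC)ccc1O[Si](C(C)C)(C(C)C)C(C)C
F6 | step 15 | methyl (1S,2R)-2-[(tert-butyldimethylsilyloxy)methyl]-6-methoxy-1-[3-methoxy-4-(triisopropylsilyloxy)phenyl]-7-(triisopropylsilyloxy)-1,2-dihydronaphthalene-3-carboxylate | COc1cc([C@H]2c3cc(O[Si](C(C)C)(C(C)C)C(C)C)c(OC)cc3C=C(C(=O)OC)[C@@H]2CO[Si](C)(C)C(C)(C)C)ccc1O[Si](C(C)C)(C(C)C)C(C)C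
A1 | alternative 1 | (E)-3-[4-(tert-butyldimethylsilyloxy)-3-methoxyphenyl]allyl 3-[4-(tert-butyldimethylsilyloxy)-3-methoxyphenyl]prop-2-yn-1-yl ether (1,6-enyne) | COc1cc(C#CCOC/C=C/c2ccc(O[Si](C)(C)C(C)(C)C)c(OC)c2)ccc1O[Si](C)(C)C(C)(C)C
A2 | alternative 1 | trans-4-aryl-1,3,3a,4-tetrahydronaphtho[2,3-c]furan bis-silyl ether | COc1cc([C@H]2c3cc(O[Si](C)(C)C(C)(C)C)c(OC)cc3C=C3COC[C@@H]32)ccc1O[Si](C)(C)C(C)(C)C
A3 | alternative 2 | 1,7-diyne bearing the C1 aryl, C2 acetoxymethyl, C3 silyloxymethyl and C4 silyloxy groups | COc1cc([C@@H](C#C)[C@@H](COC(C)=O)[C@H](CO[Si](C)(C)C(C)(C)C)[C@H](O[Si](C)(C)C(C)(C)C)C#C)ccc1OCOC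
A4 | alternative 2 | 1,2-bis(pinacolboryl)ethyne | CC1(C)OB(C#CB2OC(C)(C)C(C)(C)O2)OC1(C)C
A5 | alternative 2 | 6,7-diboryl-1-aryl-2-(acetoxymethyl)-3-(silyloxymethyl)-4-silyloxytetralin | COc1cc([C@H]2c3cc(B4OC(C)(C)C(C)(C)O4)c(B4OC(C)(C)C(C)(C)O4)cc3[C@@H](O[Si](C)(C)C(C)(C)C)[C@@H](CO[Si](C)(C)C(C)(C)C)[C@@H]2COC(C)=O)ccc1OCOC
A6 | alternative 3 | ten-membered benzo-fused allylic lactone (drawn with an E alkene) | COc1cc([C@@H]2/C=C/COC(=O)C[C@H](O[Si](C)(C)C(C)(C)C)c3cc(OC)c(O[Si](C)(C)C(C)(C)C)cc32)ccc1O[Si](C)(C)C(C)(C)C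
A7 | alternative 3 | 1-aryl-2-vinyl-4-silyloxytetralin-3-carboxylic acid | COc1cc([C@H]2c3cc(O[Si](C)(C)C(C)(C)C)c(OC)cc3[C@@H](O[Si](C)(C)C(C)(C)C)[C@H](C(=O)O)[C@@H]2C=C)ccc1O[Si](C)(C)C(C)(C)C
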